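**Retrosynthetic overview**
1. The target is reached last by cleaving the four methyl ethers of 8-(2,3-dimethoxybenzyl)-5,7-dimethoxyflavone.
2. That flavone is cut at C4–C4a: an intramolecular Friedel–Crafts acylation of (Z)-3-aryloxy-3-phenylacrylic acid closes the pyranone (ring C), the only ring built; the three benzene rings are bought.
3. Feature the strategy rests on: in ring A the ether oxygen O1 (on C8a) lies between C8, which already bears the benzyl CH2, and C4a, which bears H. C4a is the only ortho carbon open to acylation, so the 6-benzyl isomer cannot form.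
4. The acid is cut at O1–C2: oxa-Michael addition of 2-(2,3-dimethoxybenzyl)-3,5-dimethoxyphenol to ethyl phenylpropiolate, then saponification.
5. The phenol is cut at CH2–aryl: ortho-lithiated veratrole adds to 2-hydroxy-4,6-dimethoxybenzaldehyde and the carbinol is deoxygenated; the formyl carbon fixes the benzyl group between OH and OMe.

Key step: step 5

Remark: the target has no stereocentre and no stereogenic double bond, so no enantiocontrol is needed; the only stereo-elements on the way are a racemic carbinol carbon (removed in step 2) and the Z enol-ether double bond (consumed in step 5).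

**Step 1**
Reactants: 1 veratrole; 2 2-hydroxy-4,6-dimethoxybenzaldehyde
Product: 4 rac-(2,3-dimethoxyphenyl)(2-hydroxy-4,6-dimethoxyphenyl)methanol, via 2,3-dimethoxyphenyllithium 3 (not isolated)
Conditions: 1 (2.5 equiv), n-BuLi (2.3 equiv), TMEDA, Et2O, 0 °C → rt; then 2 (1.0 equiv) in THF, −78 → 0 °C; sat. aq NH4Cl; crude product used directly
Reagents that add atoms: none
Why: Methoxy-directed ortho-lithiation of veratrole followed by 1,2-addition of the aryllithium to the aldehyde; one equivalent is spent on the phenol O–H, the lithium phenoxide aldehyde should still accept the hard aryllithium, and the new carbinol carbon forms as a racemate that is removed in step 2.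

**Step 2**
Reactants: 4 rac-(2,3-dimethoxyphenyl)(2-hydroxy-4,6-dimethoxyphenyl)methanol
Product: 5 2-(2,3-dimethoxybenzyl)-3,5-dimethoxyphenol
Conditions: Et3SiH (5 equiv), TFA (5 equiv), CH2Cl2, −20 → 0 °C, slow addition of 4 to the silane/acid mixture
Reagents that add atoms: none
Why: Ionic hydrogenation, in which TFA ionises the doubly benzylic carbinol to a diarylmethyl cation stabilised by the ortho-OH and the ortho/para methoxy groups and Et3SiH transfers hydride to it; the methyl ethers and the phenol should be untouched and the stereocentre disappears.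

**Step 3**
Reactants: 5 2-(2,3-dimethoxybenzyl)-3,5-dimethoxyphenol; 6 ethyl phenylpropiolate
Product: 7 ethyl (Z)-3-[2-(2,3-dimethoxybenzyl)-3,5-dimethoxyphenoxy]-3-phenylprop-2-enoate
Conditions: K2CO3 (1.2 equiv), DMF, 80 °C
Reagents that add atoms: none
Why: Base-mediated oxa-Michael addition of the phenoxide to the β-carbon of the ynoate with protonation anti to the incoming oxygen, which should favour the Z ester (ArO cis to CO2Et); aprotic DMF favours O- over C-attack, and any E ester is carried on because step 5 equilibrates the geometry.

**Step 4**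
Reactants: 7 ethyl (Z)-3-[2-(2,3-dimethoxybenzyl)-3,5-dimethoxyphenoxy]-3-phenylprop-2-enoate
Product: 8 (Z)-3-[2-(2,3-dimethoxybenzyl)-3,5-dimethoxyphenoxy]-3-phenylprop-2-enoic acid
Conditions: LiOH·H2O (3 equiv), THF/MeOH/H2O, rt → 40 °C; then 1 M HCl to pH 3, 0 °C
Reagents that add atoms: lithium hydroxide (its oxygen becomes the carboxyl OH), [Li+].[OH-]
Why: Ester saponification; once the carboxylate has formed the β-carbon is deactivated towards hydroxide, so the aryl vinyl ether should be kept, and cold mild acidification avoids enol-ether hydrolysis.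

**Step 5**
Reactants: 8 (Z)-3-[2-(2,3-dimethoxybenzyl)-3,5-dimethoxyphenoxy]-3-phenylprop-2-enoic acid
Product: 9 8-(2,3-dimethoxybenzyl)-5,7-dimethoxy-2-phenyl-4H-chromen-4-one
Conditions: Eaton's reagent (7.7 wt% P2O5 in MeSO3H), rt → 45 °C; poured onto ice, NaHCO3
Reagents that add atoms: none
Why: Intramolecular Friedel–Crafts acylation of a 3-aryloxycinnamic acid, the classical acid-mediated route from such acids to flavones: P2O5/MeSO3H turns the carboxyl group into a mixed anhydride or acylium ion conjugated with the enol ether, C6 of the aryloxy ring (the future C4a) attacks it, and loss of the proton from the arenium ion gives the C4–C4a bond and the pyranone. The ring closes in a six-membered mode, exo at the acyl carbon and endo with respect to the arene π-bond C4a–C8a, that is 6-endo as counted on the arene. No stereocentre is formed. The step needs regioselectivity on ring A and gets it from the substitution pattern: the ether oxygen has a single unsubstituted ortho carbon, activated by one ortho and one para methoxy group, because the other ortho carbon carries the benzyl CH2, so only the 8-benzyl flavone can form. Attack on the dimethoxybenzyl ring would need a nine-membered ring, and attack on the 3-phenyl group (indenone formation) needs the E acid and an unactivated ring. The step also needs the carboxyl group cis to the aryloxy oxygen: protonation of the carbonyl gives a cation delocalised onto C3 and the ether oxygen, which lowers the C2–C3 rotation barrier so that E acid is converted into the reacting Z form, while P2O5 binds the water and keeps the enol ether from hydrolysing.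

**Step 6**
Reactants: 9 8-(2,3-dimethoxybenzyl)-5,7-dimethoxy-2-phenyl-4H-chromen-4-one
Product: 10 8-(2,3-dihydroxybenzyl)-5,7-dihydroxy-2-phenyl-4H-chromen-4-one
Conditions: BBr3 (10 equiv), CH2Cl2, −78 °C → rt, argon; then ice/H2O
Reagents that add atoms: none
Why: Lewis-acid ether cleavage, in which BBr3 complexes each ether oxygen and bromide attacks the methyl group (the 5-OMe assisted by chelation to the C4 carbonyl); under anhydrous, non-protic conditions the pyranone should not open, so the 8-benzyl group is not scrambled to C6 by a Wessely–Moser rearrangement.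

**Compound list**
1 | veratrole (1,2-dimethoxybenzene) | COc1ccccc1OC | starting material
2 | 2-hydroxy-4,6-dimethoxybenzaldehyde | COc1cc(O)c(C=O)c(OC)c1 | starting material
3 | 2,3-dimethoxyphenyllithium | [Li]c1cccc(OC)c1OC | intermediate
4 | rac-(2,3-dimethoxyphenyl)(2-hydroxy-4,6-dimethoxyphenyl)methanol | OC(c1cccc(OC)c1OC)c1c(O)cc(OC)cc1OC | intermediate
5 | 2-(2,3-dimethoxybenzyl)-3,5-dimethoxyphenol | COc1cc(O)c(Cc2cccc(OC)c2OC)c(OC)c1 | intermediate
6 | ethyl phenylpropiolate (ethyl 3-phenylprop-2-ynoate) | CCOC(=O)C#Cc1ccccc1 | starting material
7 | ethyl (Z)-3-[2-(2,3-dimethoxybenzyl)-3,5-dimethoxyphenoxy]-3-phenylprop-2-enoate | CCOC(=O)/C=C(\Oc1cc(OC)cc(OC)c1Cc1cccc(OC)c1OC)c1ccccc1 | intermediate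
8 | (Z)-3-[2-(2,3-dimethoxybenzyl)-3,5-dimethoxyphenoxy]-3-phenylprop-2-enoic acid | OC(=O)/C=C(\Oc1cc(OC)cc(OC)c1Cc1cccc(OC)c1OC)c1ccccc1 | intermediate
9 | 8-(2,3-dimethoxybenzyl)-5,7-dimethoxy-2-phenyl-4H-chromen-4-one | O=c1cc(-c2ccccc2)oc2c(Cc3cccc(OC)c3OC)c(OC)cc(OC)c12 | intermediate
10 | 8-(2,3-dihydroxybenzyl)-5,7-dihydroxy-2-phenyl-4H-chromen-4-one (CNP0031733.0) | O=c1cc(-c2ccccc2)oc2c(Cc3cccc(O)c3O)c(O)cc(O)c12 | target

**Totals**
Total step count: 6. Longest linear sequence: 6 steps (2 → 4 → 5 → 7 → 8 → 9 → 10).

**Steps most likely to fail**

Step 5 (key step). What may go wrong: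
- ipso attack at the benzyl-bearing ortho carbon with loss or migration of the benzyl group;
- acid hydrolysis of the enol ether, which returns the phenol;
- methanesulfonylation or intermolecular acylation of the electron-rich rings if the mixture is heated.

The fallback sets out from 5 and comes back at 9. Phenol 5 would be acetylated ortho to the hydroxyl group (Ac2O, BF3·OEt2, 60 °C; O-acetylation and chelation-controlled Fries shift) to give 1-[3-(2,3-dimethoxybenzyl)-2-hydroxy-4,6-dimethoxyphenyl]ethanone F1. Claisen–Schmidt condensation with benzaldehyde (KOH, EtOH, rt) should give (E)-1-[3-(2,3-dimethoxybenzyl)-2-hydroxy-4,6-dimethoxyphenyl]-3-phenylprop-2-en-1-one F2. Oxidative cyclisation with catalytic I2 in DMSO at 120–130 °C should then give flavone 9. The benzyl position stays fixed because the only hydroxyl ortho to the acyl group is the one next to the benzyl carbon.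

Step 3. What may go wrong:
- slow or reversible addition of the hindered, ortho-substituted phenoxide;
- C-alkylation of the electron-rich ring by the ynoate;
- formation of mainly the E ester.

The fallback sets out from 6 and 5 and comes back at 7. Ynoate 6 would be hydrobrominated (LiBr, AcOH, 70 °C, anti addition) to ethyl (Z)-3-bromo-3-phenylprop-2-enoate F3. F3 would then be coupled with phenol 5 in a copper-catalysed vinyl C–O coupling (CuI, N,N-dimethylglycine, Cs2CO3, dioxane, 90 °C). This should proceed with retention of the double-bond geometry and give 7 directly as the Z isomer.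

Step 2. What may go wrong:
- capture of the stabilised diarylmethyl cation (or the derived o-quinone methide) by the electron-rich ring of a second molecule instead of by the silane;
- decomposition of the acid-labile carbinol during handling.

The fallback sets out from 2 and comes back at 5. Aldehyde 2 would be O-benzylated (BnBr, K2CO3, DMF, rt) to 2-(benzyloxy)-4,6-dimethoxybenzaldehyde F4. One equivalent of aryllithium 3 would then add to give rac-[2-(benzyloxy)-4,6-dimethoxyphenyl](2,3-dimethoxyphenyl)methanol F5, which has no free ortho-hydroxyl and is less labile. Hydrogenolysis (H2, Pd/C, EtOAc/AcOH, rt) should remove the O-benzyl group and the doubly benzylic hydroxyl in one operation without a free cation in solution, giving 5.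

**Further compounds**
F1 | step 5 | 1-[3-(2,3-dimethoxybenzyl)-2-hydroxy-4,6-dimethoxyphenyl]ethanone | CC(=O)c1c(O)c(Cc2cccc(OC)c2OC)c(OC)cc1OC
F2 | step 5 | (E)-1-[3-(2,3-dimethoxybenzyl)-2-hydroxy-4,6-dimethoxyphenyl]-3-phenylprop-2-en-1-one | O=C(/C=C/c1ccccc1)c1c(O)c(Cc2cccc(OC)c2OC)c(OC)cc1OC
F3 | step 3 | ethyl (Z)-3-bromo-3-phenylprop-2-enoate | CCOC(=O)/C=C(\Br)c1ccccc1
F4 | step 2 | 2-(benzyloxy)-4,6-dimethoxybenzaldehyde | COc1cc(OCc2ccccc2)c(C=O)c(OC)c1
F5 | step 2 | rac-[2-(benzyloxy)-4,6-dimethoxyphenyl](2,3-dimethoxyphenyl)methanol | OC(c1cccc(OC)c1OC)c1c(OCc2ccccc2)cc(OC)cc1OC
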